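Take the amounts first: west holds 2.50 of partner per starting material, but the rate reads free [partner], not the charge.

the same everywhere: starting material 0.18 M; time 10 h
- west: partner 0.450 M
- south-west: partner 0.590 M

    partner + mono adduct → bis adduct + by-product (k1 = 0.0205 M⁻¹ h⁻¹)
    partner + bis adduct → tris adduct + by-product (k2 = 0.0613 M⁻¹ h⁻¹)
    partner + by-product ⇌ idle adduct, settled at all times (K3 = 2.1 M⁻¹)
    starting material + partner → mono adduct + by-product (k4 = 0.133 M⁻¹ h⁻¹)
    partner + tris adduct → tetra adduct + by-product (k5 = 0.140 M⁻¹ h⁻¹)

* part of the starting material that has reacted at the end, west
* part of the starting material that has reacted at the end, south-west
* what raising the concentration of partner from its lowest to its highest value here does to the part of the starting material that has reacted (changes below 5 percentage points count as none) (it rises / it falls / no change)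

- amounts and yields of by-product count idle adduct too
- run time (west): 10 h

Climb the ladder of times from the top. The binding is kept at balance, so by-product shares itself out as it forms; in west, with 0.94 for the equilibrium constant times [partner] at the start, a share of 0.486 goes to idle adduct at the start. Next comes the addition to starting material, with a half-life of 12 h at charged levels in west. The addition to tris adduct has a similar time, 11 h, but it waits for tris adduct, which comes through two slower rungs, 25 h for bis adduct and 75 h for mono adduct. Drop those rungs from the partner count, because the mono adduct half-life is longer than the run. Mono adduct collects.

Follow free [partner], then. Treat the loss of starting material as pseudo-first-order: the part reacted is one minus the exponential of minus 0.133 M⁻¹ h⁻¹ times mean free [partner] times time.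

Call the toll the partner lost per starting material reacted, one for the addition plus the bound share: 1.49 in west. At charged [partner], west reaches 45.0%. Half the toll on that conversion leaves a mean of 0.390 M, hence 40.5%. South-west has toll 1.55, first pass 54.4%, mean 0.514 M, hence 49.5%. The gap of 9.1 percentage points clears the mark.

The forecast gives 40.3% (38% to 43%) for west and 49.5% (46.5% to 52%) for south-west, and says it rises: “Averaging that free partner over the 10 h gives roughly 40% and 50% reacted”.

The simulation gives 40.4% for west and 49.2% for south-west, and the part reacted changes by 8.8 points: it rises. West has 76% of its charged partner left at the end, so its toll over the whole run reads 1.48. Now charge the neighbour of west with 0.77 M of partner. Its toll is higher, 1.62. Its first pass is 64.1%, its mean free partner 0.677 M, and its reckoned part reacted 59.3%. That neighbour reads 58.8%.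

The numbers are assumed; the flask was simulated.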